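3 questions stand open, and the practical one is whether the maple flask, left for 130 h, turns its substrate over or stops far short.

| flask | substrate | coupling partner | catalyst | product | time |
|---|---|---|---|---|---|
| alder | 0.250 M | 0.300 M | 0.0250 M |  |  |
| cedar | 0.250 M | 0.300 M | 0.0250 M | 0.0750 M |  |
| ash | 0.250 M | 0.450 M | 0.0250 M |  |  |
| elm | 0.250 M | 0.300 M | 0.0130 M |  |  |
| maple | 0.250 M | 0.300 M | 0.0250 M |  | 130 h |

- alder run (time / h: [product] / M): 0.84: 0.0027; 1.4: 0.0048; 2.5: 0.0119; 4.2: 0.0218; 7.2: 0.0413; 12: 0.0559; 21: 0.0609
- cedar run (time / h: [product] / M): 0.84: 0.0928; 1.4: 0.1006; 2.5: 0.1191; 4.2: 0.1438; 7.2: 0.1710; 12: 0.1860; 21: 0.1911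
- ash run (time / h: [product] / M): 0.84: 0.0050; 1.4: 0.0027; 2.5: 0.0182; 4.2: 0.0286; 7.2: 0.0600; 12: 0.0828; 21: 0.1006
- elm run (time / h: [product] / M): 0.84: 0.0010; 1.4: 0.0014; 2.5: 0.0071; 4.2: 0.0148; 7.2: 0.0239; 12: 0.0353; 21: 0.0436

(scatter of a reading: 0.002 M)

* order of the initial rate in [coupling partner], near the charge of the alder run, the rate being that where two percent of its substrate are product
* order of the initial rate in [catalyst], near the charge of the alder run, the rate being that where two percent of its substrate are product
* product in the maple run at 130 h, as a share of the substrate charged

- Overall: substrate + coupling partner -> product, with catalyst as catalyst.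
- Constant volume, constant temperature.
- Bound and free are read together.
- An order is taken over about fifteen percent of the charge, up and down.

Turn the question round: what must be true of maple for it to finish? Each product molecule takes up one molecule of coupling partner, and on paper substrate is the limiting reagent, with 0.250 M charged, less than the 0.300 M of coupling partner. So follow one molecule of coupling partner to its fork: it enters product, or it does not. The fork odds, meaning product made divided by coupling partner charged and not turned into product, must reach 5.00 for a finish.

The alder flask, with the same charge as maple, read 0.0609 M at 21 h, which gives odds of 0.255, a factor of 19.6 short. The cedar flask, charged with added product, made 0.116 M by that time, so its odds of 0.631 are higher than alder's but still far below the 5.00 required.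

The working estimate here is for flasks with the same charges of substrate and coupling partner and no added product, compared at one time: if the competing fork keeps its pace, the odds move in step with the rate of making product. Alder's readings gained 0.00500 M in the last 9.00 h, less than the 0.0146 M of the shorter 4.80 h before. So the reckoning here commits maple to a little above the 24.4 % of the substrate charged that alder's reading at 21 h shows.

The forecast gives 27 % for maple, above that reading of alder, with orders of 0.9 in coupling partner and 0.7 in catalyst, and it reads the halt this way: “The stall itself looks like catalyst death”.

The flask gives 26.3 % for maple, with orders of 0.71 in catalyst and 0.70 in coupling partner, the latter below the forecast's 0.9.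

    catalyst + substrate → catalyst-substrate complex (2.347 M⁻¹ h⁻¹)
    catalyst-substrate complex + coupling partner → product + catalyst (1.757 M⁻¹ h⁻¹)
    coupling partner → lost reagent (0.1372 h⁻¹)
    substrate + coupling partner + product → 2 product (3.071 M⁻² h⁻¹)

Coupling partner has a step of its own to lost reagent, with a constant of 0.137 h⁻¹. Maple's 0.0658 M of product puts its odds at 0.281, still far under 5.00. The elm flask ran at 0.62 of alder's rate, both taken where 2 percent of alder's substrate had turned, so the estimate turns alder's odds at 21 h into 0.157 for elm at that time, or 0.0407 M of product, and elm read 0.0436 M there.

The runs are calculated on assumed constants; the scatter is artificial.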